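**Retrosynthetic overview**

1. Target 24 ⇐ Mitsunobu esterification (inversion at C6) of the 6β-alcohol 22 with 4-hydroxybenzoic acid; 22 ⇐ enedione 20 by hydroxyl-directed C6 reduction and hydrogenation of the isopropenyl group.
2. 20 ⇐ acid-triggered opening of the dihydrofuran (ring B) of tricycle 17: the tether oxygen stays on C6, its CMe2 carbon becomes the C4 side chain, and H-5 is fixed by the cis A/B fusion.
3. 17 ⇐ trienone 13 (CBS reduction and acetylation at C2, enol-ether hydrolysis at C9). 13 ⇐ key step: Rh-catalysed intramolecular Buchner reaction of diazoketone 11, which closes five-membered ring A and turns the benzene ring into the seven-membered ring in one operation, setting quaternary C1 from C4.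
4. 11 ⇐ benzofuranone 3 by enantioselective allylation (sets C4), oxidative cleavage and acylation of diazoethane; 3 ⇐ 2,5-dimethoxytoluene 1 + 2-bromoisobutyryl bromide 2.
5. Ring order: temporary dihydrofuran ring B (step 1) → ring A and the seven-membered ring together (step 6) → ring B opened (step 10).

Atom labels (daucane numbering): C1 = methyl-bearing ring-fusion carbon; C2 (OAc), C3, C4 (OH, isopropyl), C5 (ring-fusion CH) complete ring A; C6 (ester), C7=C8(Me), C9 (C=O), C10 complete the seven-membered ring. β = face of the C1 methyl, α = opposite face.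

The sense of induction in step 2 is not assigned in advance; whichever BINOL enantiomer gives the (S)-alcohol 5 is used.

**Route**

Step 1
Reactants: 1 1,4-dimethoxy-2-methylbenzene; 2 2-bromo-2-methylpropanoyl bromide
Product: 3 5-methoxy-2,2,6-trimethyl-1-benzofuran-3(2H)-one
Conditions: AlCl3 (2.5 equiv), ClCH2CH2Cl, 0 → 70 °C
Reagents that add atoms: none
Why: Friedel–Crafts acylation para to the methyl group, then in the same pot AlCl3 cleaves the methoxy group chelated to the new ketone and the phenoxide displaces the tertiary α-bromide to close the benzofuranone; no stereocentre.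

Step 2
Reactants: 3 5-methoxy-2,2,6-trimethyl-1-benzofuran-3(2H)-one; 4 tetraallylstannane
Product: 5 (3S)-3-allyl-5-methoxy-2,2,6-trimethyl-2,3-dihydro-1-benzofuran-3-ol
Conditions: Ti(OiPr)4 (30 mol%), BINOL (30 mol%, enantiomer giving the (S)-alcohol), iPrOH (20 equiv), CH2Cl2, rt
Reagents that add atoms: none
Why: titanium–BINOL-catalysed enantioselective allylation of a non-enolisable ketone whose two flanks (aryl versus O-bearing quaternary carbon) differ strongly; the catalyst sets the tertiary carbinol (future C4) as (S).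

Step 3
Reactants: 5 (3S)-3-allyl-5-methoxy-2,2,6-trimethyl-2,3-dihydro-1-benzofuran-3-ol
Product: 6 triethylsilyl ether of 5
Conditions: Et3SiOTf, 2,6-lutidine, CH2Cl2, −78 → 0 °C
Reagents that add atoms: triethylsilyl trifluoromethanesulfonate, CC[Si](CC)(CC)OS(=O)(=O)C(F)(F)F
Why: silyl triflate silylation of a hindered tertiary alcohol; the bulky silyl ether prevents O–H insertion in step 6 and is a poor leaving group next to the later enol ether.

Step 4
Reactants: 6 triethylsilyl ether of 5
Product: 7 2-[(3S)-5-methoxy-2,2,6-trimethyl-3-(triethylsilyloxy)-2,3-dihydro-1-benzofuran-3-yl]acetic acid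
Conditions: KMnO4 (5 mol%), NaIO4 (4.1 equiv), K2CO3 (0.3 equiv), tBuOH/H2O, rt; work-up at pH 4
Reagents that add atoms: sodium periodate, [Na+].[O-]I(=O)(=O)=O; water, O
Why: Lemieux–von Rudloff oxidative cleavage of the terminal alkene to the carboxylic acid under buffered conditions that spare the silyl ether and the arene; the stereocentre is untouched.

Step 5
Reactants: 7 2-[(3S)-5-methoxy-2,2,6-trimethyl-3-(triethylsilyloxy)-2,3-dihydro-1-benzofuran-3-yl]acetic acid; 8 N-ethyl-N-nitrosourea
Product: 11 3-diazo-1-[(3S)-5-methoxy-2,2,6-trimethyl-3-(triethylsilyloxy)-2,3-dihydro-1-benzofuran-3-yl]butan-2-one, via mixed anhydride 9 (not isolated), via diazoethane 10 (not isolated)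
Conditions: iBuOCOCl, N-methylmorpholine, THF, −20 °C; then CH3CHN2 in Et2O (from 8, KOH, Et2O/H2O, 0 °C), −20 → 0 °C
Reagents that add atoms: none
Why: acylation of a diazoalkane by a mixed carbonic anhydride (Arndt–Eistert-type diazoketone synthesis) gives the α-methyl α-diazoketone without touching the stereocentre.

Step 6 (key step)
Reactants: 11 3-diazo-1-[(3S)-5-methoxy-2,2,6-trimethyl-3-(triethylsilyloxy)-2,3-dihydro-1-benzofuran-3-yl]butan-2-one
Product: 13 tricyclic trienone, via norcaradiene 12 (not isolated)
Conditions: Rh2(O2CtBu)4 (1 mol%), CH2Cl2, slow addition of 11, 0 °C → rt; chromatography on Et3N-deactivated silica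
Reagents that add atoms: none
Why: intramolecular Buchner reaction (arene cyclopropanation by the rhodium carbenoid, then disrotatory 6π ring opening of the norcaradiene). The dihydrofuran holds CMe2 in the arene plane, so the carbenoid tether and OSiEt3 lie on opposite faces. The carbenoid therefore adds to the only free ipso–ortho bond anti to OSiEt3, placing the C1 methyl cis to CMe2 and trans to O4. C4 carries no hydrogen, so C–H insertion cannot compete, and the bulky carboxylate ligand slows 1,2-hydride shift of the α-methyl carbenoid.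

Step 7
Reactants: 13 tricyclic trienone
Product: 14 2α-alcohol
Conditions: (S)-2-methyl-CBS-oxazaborolidine (20 mol%), catecholborane, toluene, −78 °C
Reagents that add atoms: none
Why: Corey–Bakshi–Shibata reduction; with quaternary C1 as the large and C3H2 as the small flank, the (S)-catalyst delivers hydride to the β face of the C2 ketone and gives the 2α-alcohol, while catecholborane at −78 °C leaves the enol ethers alone.

Step 8
Reactants: 14 2α-alcohol
Product: 15 2α-acetate
Conditions: Ac2O, DMAP, Et3N, CH2Cl2, rt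
Reagents that add atoms: acetic anhydride, CC(=O)OC(C)=O
Why: DMAP-catalysed acetylation of the secondary alcohol with retention; the tertiary oxygen is still silylated.

Step 9
Reactants: 15 2α-acetate
Product: 17 dienone alcohol, via silyl ether dienone 16 (not isolated)
Conditions: 0.5 M HCl (aq), THF, 0 °C → rt
Reagents that add atoms: water, O
Why: acid-catalysed enol-ether hydrolysis: protonation at C10, the unhindered terminus of the trienyl ether, and loss of methanol give the C9 ketone; the ring-B enol ether is then conjugated to the enone and hydrolyses only slowly, and the tertiary silyl ether is cleaved; no stereocentre is touched.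

Step 10
Reactants: 17 dienone alcohol
Product: 20 isopropenyl enedione, via trifluoroacetate 18 (not isolated), via ring-opened trifluoroacetate 19 (not isolated)
Conditions: (CF3CO)2O (3 equiv), TfOH (0.2 equiv), CH2Cl2, −40 → −10 °C; then Et3N, MeOH, 0 °C
Reagents that add atoms: none
Why: Proposed new method: acid-catalysed trifluoroacetylation first caps O4, which switches off the pinacol-type 1,2-shift; TfOH then protonates the enol ether at C5 on the α face, because rings A and B must stay cis-fused, and this sets H-5 α; the tert-alkyl oxocarbenium ion collapses by C–O heterolysis to the C6 ketone and a tertiary cation that loses a methyl proton to give the isopropenyl group (E1), and Et3N/MeOH removes the trifluoroacetate; the closest known reaction type is the acid cleavage of tert-butyl enol ethers and tert-butyl ethers to the carbonyl or hydroxyl compound and isobutene.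

Step 11
Reactants: 20 isopropenyl enedione
Product: 21 6β-alcohol
Conditions: Me4NBH(OAc)3, MeCN/AcOH, −30 °C
Reagents that add atoms: none
Why: hydroxyl-directed triacetoxyborohydride reduction (Evans–Saksena type): only the C6 ketone, β to the free C4 hydroxyl, is reduced; delivery from the α-oriented O4 across the α face (the β face is screened by C1 with its methyl and by the C4 side chain) gives the 6β-alcohol.

Step 12
Reactants: 21 6β-alcohol
Product: 22 isopropyl 6β-alcohol
Conditions: H2 (3 atm), RhCl(PPh3)3 (5 mol%), benzene/EtOH, rt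
Reagents that add atoms: none
Why: homogeneous hydrogenation reduces the 1,1-disubstituted isopropenyl alkene and leaves the trisubstituted conjugated C7=C8 bond, as in the selective hydrogenation of carvone; no stereocentre is formed.

Step 13
Reactants: 22 isopropyl 6β-alcohol; 23 4-hydroxybenzoic acid
Product: 24 target
Conditions: PPh3, DIAD, THF, 0 °C → rt
Reagents that add atoms: none
Why: Mitsunobu esterification: the carboxylate attacks C6 from the open α face with inversion, turning the 6β-alcohol into the 6α-ester; the carboxylic acid reacts in preference to its phenol and the tertiary C4 hydroxyl is inert, so no protecting group is needed.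

**Compound list**

1 | 1,4-dimethoxy-2-methylbenzene (2,5-dimethoxytoluene) | COc1ccc(OC)c(C)c1 | starting material
2 | 2-bromo-2-methylpropanoyl bromide | CC(C)(Br)C(=O)Br | starting material
3 | 5-methoxy-2,2,6-trimethyl-1-benzofuran-3(2H)-one | COc1cc2C(=O)C(C)(C)Oc2cc1C | intermediate
4 | tetraallylstannane | C=CC[Sn](CC=C)(CC=C)CC=C | starting material
5 | (3S)-3-allyl-5-methoxy-2,2,6-trimethyl-2,3-dihydro-1-benzofuran-3-ol | C=CC[C@@]1(O)C(C)(C)Oc2cc(C)c(OC)cc12 | intermediate
6 | (3S)-3-allyl-5-methoxy-2,2,6-trimethyl-3-(triethylsilyloxy)-2,3-dihydro-1-benzofuran | C=CC[C@@]1(O[Si](CC)(CC)CC)C(C)(C)Oc2cc(C)c(OC)cc12 | intermediate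
7 | 2-[(3S)-5-methoxy-2,2,6-trimethyl-3-(triethylsilyloxy)-2,3-dihydro-1-benzofuran-3-yl]acetic acid | OC(=O)C[C@@]1(O[Si](CC)(CC)CC)C(C)(C)Oc2cc(C)c(OC)cc12 | intermediate
8 | N-ethyl-N-nitrosourea | CCN(N=O)C(N)=O | starting material
9 | mixed anhydride of 7 with isobutyl carbonic acid | CC(C)COC(=O)OC(=O)C[C@@]1(O[Si](CC)(CC)CC)C(C)(C)Oc2cc(C)c(OC)cc12 | intermediate (not isolated)
10 | diazoethane | CC=[N+]=[N-] | intermediate (not isolated)
11 | 3-diazo-1-[(3S)-5-methoxy-2,2,6-trimethyl-3-(triethylsilyloxy)-2,3-dihydro-1-benzofuran-3-yl]butan-2-one | CC(=[N+]=[N-])C(=O)C[C@@]1(O[Si](CC)(CC)CC)C(C)(C)Oc2cc(C)c(OC)cc12 | intermediate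
12 | norcaradiene: cyclopropane C1–C5–C10 fused to cyclopentanone ring A, to dihydrofuran ring B and to the cyclohexadiene C9(OMe)=C8(Me)–C7H=C6(O); C1 methyl on the diene side | C[C@]12C(=O)C[C@@]3(O[Si](CC)(CC)CC)C(C)(C)OC4=CC(C)=C(OC)[C@@H]1[C@@]243 | intermediate (not isolated)
13 | tricyclic trienone: ring A C1(Me β)–C2(=O)–C3H2–C4(OSiEt3 α)–C5; seven-membered ring C5=C6–C7H=C8(Me)–C9(OMe)=C10H–C1; ring B C4–CMe2(β)–O–C6 | C[C@]12C=C(OC)C(C)=CC3=C1[C@@](O[Si](CC)(CC)CC)(CC2=O)C(C)(C)O3 | intermediate
14 | 2α-alcohol of 13 (C2–OH α, trans to the C1 methyl) | C[C@]12C=C(OC)C(C)=CC3=C1[C@@](O[Si](CC)(CC)CC)(C[C@H]2O)C(C)(C)O3 | intermediate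
15 | 2α-acetate of 14 | C[C@]12C=C(OC)C(C)=CC3=C1[C@@](O[Si](CC)(CC)CC)(C[C@H]2OC(C)=O)C(C)(C)O3 | intermediate
16 | silyl ether dienone: as 15 but C9 ketone, C10H2, C7=C8(Me), C5=C6(O) | C[C@]12CC(=O)C(C)=CC3=C1[C@@](O[Si](CC)(CC)CC)(C[C@H]2OC(C)=O)C(C)(C)O3 | intermediate (not isolated)
17 | dienone alcohol: 16 with free C4–OH (α) | C[C@]12CC(=O)C(C)=CC3=C1[C@@](O)(C[C@H]2OC(C)=O)C(C)(C)O3 | intermediate
18 | 4-O-trifluoroacetate of 17 | C[C@]12CC(=O)C(C)=CC3=C1[C@@](OC(=O)C(F)(F)F)(C[C@H]2OC(C)=O)C(C)(C)O3 | intermediate (not isolated)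
19 | ring-opened trifluoroacetate: 2α-acetoxy-4β-isopropenyl-4α-(trifluoroacetoxy)-5α-H-dauc-7-ene-6,9-dione | C[C@]12CC(=O)C(C)=CC(=O)[C@@H]1[C@@](OC(=O)C(F)(F)F)(C[C@H]2OC(C)=O)C(C)=C | intermediate (not isolated)
20 | isopropenyl enedione: 2α-acetoxy-4α-hydroxy-4β-isopropenyl-5α-H-dauc-7-ene-6,9-dione (trans-fused) | C[C@]12CC(=O)C(C)=CC(=O)[C@@H]1[C@@](O)(C[C@H]2OC(C)=O)C(C)=C | intermediate
21 | 6β-alcohol: 2α-acetoxy-4α,6β-dihydroxy-4β-isopropenyl-5α-H-dauc-7-en-9-one | C[C@]12CC(=O)C(C)=C[C@H](O)[C@@H]1[C@@](O)(C[C@H]2OC(C)=O)C(C)=C | intermediate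
22 | isopropyl 6β-alcohol: 2α-acetoxy-4α,6β-dihydroxy-5α-H-dauc-7-en-9-one | C[C@]12CC(=O)C(C)=C[C@H](O)[C@@H]1[C@@](O)(C[C@H]2OC(C)=O)C(C)C | intermediate
23 | 4-hydroxybenzoic acid | OC(=O)c1ccc(O)cc1 | starting material
24 | (1R,3R,3aR,4R,8aS)-1-acetoxy-3-hydroxy-6,8a-dimethyl-7-oxo-3-(propan-2-yl)-1,2,3,3a,4,7,8,8a-octahydroazulen-4-yl 4-hydroxybenzoate (daucane numbering 1S,2R,4R,5R,6R) | CC(=O)O[C@@H]1C[C@@](O)(C(C)C)[C@H]2[C@H](OC(=O)c3ccc(O)cc3)C=C(C)C(=O)C[C@]12C | target

**Step count and risks**

Total steps: 13. Longest linear sequence: 13 steps (1 → 24).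

Steps most likely to fail:

1. Step 10 (opening of ring B). The tertiary cation may rearrange, the allylic C4 ester may ionise, or C5 may epimerise next to the new ketone. Fallback, from 17 back to 20, avoiding any free cation: hydrolyse the enol ether normally with aqueous HCl/THF at 40 °C (C6–O cleavage, H-5 still set by the cis A/B fusion) to the hydroxyisopropyl enedione diol F3. Close the ditertiary diol with Martin sulfurane to the spiro-epoxide F4 (the exocyclic oxygen is activated and O4 attacks, so C4 is untouched). Isomerise the epoxide with Et2Al(TMP) (diethylaluminium 2,2,6,6-tetramethylpiperidide) in toluene at −40 °C, which removes a methyl proton in a syn elimination and returns 20.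

2. Step 6 (Buchner reaction of the α-methyl carbenoid). A 1,2-hydride shift to the vinyl ketone or aromatic substitution may compete. Fallback, from 7 back to 13, putting the quaternary methyl in after ring formation: convert 7 through mixed anhydride 9 with (trimethylsilyl)diazomethane into the terminal diazoketone F1. Cyclise it with Rh2(OAc)4 to the trienone lacking the angular methyl F2. Methylate its extended enolate (KN(SiMe3)2, MeI, THF, −78 °C) at C1 on the β face, anti to the axial OSiEt3 group, to give 13.

3. Step 11 (directed reduction of C6 in the enedione). Internal delivery across a trans-disposed hydroxyl/acyl pair may be slow, or the C9 ketone may compete. Fallback, from 20 back to 21, by global reduction and selective re-oxidation: reduce both ketones from the open α face with NaBH4/CeCl3 in MeOH at −78 °C to the 6β,9-diol F5 (mixture at C9). Re-oxidise only the less hindered allylic C9 alcohol with MnO2 in CH2Cl2 to return 21.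

**Further compounds**

F1 | step 6 | 1-diazo-3-[(3S)-5-methoxy-2,2,6-trimethyl-3-(triethylsilyloxy)-2,3-dihydro-1-benzofuran-3-yl]propan-2-one | [N-]=[N+]=CC(=O)C[C@@]1(O[Si](CC)(CC)CC)C(C)(C)Oc2cc(C)c(OC)cc12
F2 | step 6 | trienone 13 lacking the C1 methyl (H-1 β) | [C@H]12C=C(OC)C(C)=CC3=C1[C@@](O[Si](CC)(CC)CC)(CC2=O)C(C)(C)O3
F3 | step 10 | 2α-acetoxy-4α-hydroxy-4β-(2-hydroxypropan-2-yl)-5α-H-dauc-7-ene-6,9-dione | C[C@]12CC(=O)C(C)=CC(=O)[C@@H]1[C@@](O)(C[C@H]2OC(C)=O)C(C)(C)O
F4 | step 10 | spiro-epoxide of F3 (oxirane C4–O–CMe2, oxygen α on C4) | C[C@]12CC(=O)C(C)=CC(=O)[C@@H]1[C@]3(C[C@H]2OC(C)=O)OC3(C)C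
F5 | step 11 | 2α-acetoxy-4β-isopropenyl-5α-H-dauc-7-ene-4α,6β,9-triol (mixture at C9) | C[C@]12CC(O)C(C)=C[C@H](O)[C@@H]1[C@@](O)(C[C@H]2OC(C)=O)C(C)=C
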